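**Plan**
- Retrosynthesis: C4–C5 is cut first (alkenyl triflate + aldehyde). Then the lactone C6–O bond (epoxide opening by the ester, with inversion), then C7–C8 (indium Barbier union of a furanone aldehyde with a 2-(bromomethyl)acrylate). Last, the furanone (O–C3 and C1–C2 through a hydroxy-ynone) and C9–C10 (allylation of a lactate enolate).
- Enabling feature: the nine-membered oxacycle O–C3–C4–C5–C6–C7–C8–C9–C10 holds the unit C15H2=C4–C5H(OH) next to the lactone carbinol C6. This is the retron of an alkenylmetal addition to an α-oxygenated aldehyde. The cis-fused lactone (C6/C7) and the flat furanone (O, C3, C2, C1, C10) place both reacting ends on one face.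
- Forward order: furanone ring (step 5), union of the two fragments (step 10), α-methylene lactone (step 14), nine-membered ring last (step 16), which gives the target directly.
- Stereochemistry: C10 from D-lactic acid; C6 from D-glyceraldehyde acetonide, used with one inversion; C7 and C8 from the chair transition state and the allylic stereocentre in step 10; C5 from Felkin–Anh addition in step 16.

Key step: step 16

Remark: locants follow the germacranolide frame of the target (C1 ketone, C2=C3 enol ether, C4=C15 methylene, C5 carbinol, C6 lactone carbinol, C7, C8 acyloxy carbon, C9, C10 quaternary carbon, C11=C13, C12 lactone carbonyl, C14 methyl); 2-ethynyl-2-methyl-1,3-dioxolane (5) is taken as purchasable.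

**Route**

Step 1
Reactants: 1 D-lactic acid
Product: 2 (2R,5R)-2-tert-butyl-5-methyl-1,3-dioxolan-4-one
Conditions: pivalaldehyde, TsOH·H2O (cat.), H2SO4 (cat.), pentane, reflux, water separator; recrystallisation
Reagents that add atoms: pivalaldehyde, CC(C)(C)C=O
Why: Acid-catalysed acetalisation should give the cis-dioxolanone as the thermodynamic, crystalline isomer, so the lactate stereocentre fixes the acetal carbon that steers step 2.

Step 2
Reactants: 2 (2R,5R)-2-tert-butyl-5-methyl-1,3-dioxolan-4-one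
Product: 3 (2R,5S)-2-tert-butyl-5-methyl-5-(prop-2-en-1-yl)-1,3-dioxolan-4-one
Conditions: LiN(i-Pr)2, THF, −78 °C; allyl bromide, −78 → −30 °C; aq NH4Cl
Reagents that add atoms: allyl bromide, C=CCBr
Why: Alkylation of the lithium enolate of a lactic acid dioxolanone (self-regeneration of stereocentres) takes place anti to the tert-butyl group, so allyl replaces hydrogen with retention and sets the quaternary centre that becomes C10.

Step 3
Reactants: 3 (2R,5S)-2-tert-butyl-5-methyl-5-(prop-2-en-1-yl)-1,3-dioxolan-4-one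
Product: 4 (2S)-2-hydroxy-N-methoxy-N,2-dimethylpent-4-enamide
Conditions: MeNHOMe·HCl, i-PrMgCl, THF, −20 → 0 °C; aq NH4Cl
Reagents that add atoms: N,O-dimethylhydroxylamine hydrochloride, CNOC.Cl
Why: The chloromagnesium amide opens the activated acetal ester (Weinreb amide formation by aminolysis), the hemiacetal then loses pivalaldehyde, and the quaternary centre is not touched.

Step 4
Reactants: 4 (2S)-2-hydroxy-N-methoxy-N,2-dimethylpent-4-enamide; 5 2-ethynyl-2-methyl-1,3-dioxolane
Product: 6 (4S)-4-hydroxy-4-methyl-1-(2-methyl-1,3-dioxolan-2-yl)hept-6-en-1-yn-3-one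
Conditions: 5 (3.3 equiv), n-BuLi (3.2 equiv), THF, −78 °C; then 4, −78 → −20 °C; aq NH4Cl
Reagents that add atoms: none
Why: Weinreb ketone synthesis, in which the first equivalent of acetylide deprotonates the tertiary alcohol and the chelated tetrahedral intermediate stops the addition at the ynone.

Step 5
Reactants: 6 (4S)-4-hydroxy-4-methyl-1-(2-methyl-1,3-dioxolan-2-yl)hept-6-en-1-yn-3-one
Product: 8 (2S)-5-acetyl-2-methyl-2-(prop-2-en-1-yl)furan-3(2H)-one, via ketal furanone 7 (not isolated)
Conditions: K2CO3 (0.2 equiv), MeOH, 0 °C → rt; then 2 M HCl, THF, rt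
Reagents that add atoms: water, O
Why: Base-mediated 5-endo-dig oxa-Michael addition of the tertiary alkoxide to the ynone should give the 3(2H)-furanone (any methanol adduct of the ynone converges to it in the acid stage), and aqueous acid then hydrolyses the ketal to the methyl ketone.

Step 6
Reactants: 8 (2S)-5-acetyl-2-methyl-2-(prop-2-en-1-yl)furan-3(2H)-one
Product: 9 1-[(5S)-5-methyl-4-oxo-5-(prop-2-en-1-yl)-4,5-dihydrofuran-2-yl]ethenyl trifluoromethanesulfonate
Conditions: KN(SiMe3)2, THF, −78 °C; PhNTf2, −78 → 0 °C; aq NH4Cl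
Reagents that add atoms: N-phenylbis(trifluoromethanesulfonimide), O=S(=O)(N(c1ccccc1)S(=O)(=O)C(F)(F)F)C(F)(F)F
Why: The acetyl methyl group is the only enolisable position, so kinetic deprotonation and O-sulfonylation (enol triflate formation) should give the 2-triflyloxy diene.

Step 7
Reactants: 9 1-[(5S)-5-methyl-4-oxo-5-(prop-2-en-1-yl)-4,5-dihydrofuran-2-yl]ethenyl trifluoromethanesulfonate
Product: 10 1-[(5S)-5-methyl-4-oxo-5-(2-oxoethyl)-4,5-dihydrofuran-2-yl]ethenyl trifluoromethanesulfonate
Conditions: OsO4 (2 mol %), NaIO4 (4 equiv), 2,6-lutidine, 1,4-dioxane/H2O (3:1), rt; used at once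
Reagents that add atoms: sodium periodate, [Na+].[O-]I(=O)(=O)=O; osmium tetroxide (catalytic oxygen carrier), O=[Os](=O)(=O)=O
Why: Lemieux–Johnson oxidation, in which the isolated electron-rich monosubstituted alkene should be dihydroxylated far faster than the electron-poor enol triflate and push–pull furanone alkenes, and periodate cleaves the diol to the aldehyde, which is not stored because base can expel its β-oxygen.

Step 8
Reactants: 11 (R)-2,2-dimethyl-1,3-dioxolane-4-carbaldehyde (D-glyceraldehyde acetonide); 12 tert-butyl acrylate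
Product: 13 tert-butyl 2-{[(4R)-2,2-dimethyl-1,3-dioxolan-4-yl](hydroxy)methyl}prop-2-enoate (both carbinol epimers)
Conditions: DABCO (1.0 equiv), 1,4-dioxane/H2O (1:1), rt
Reagents that add atoms: none
Why: Morita–Baylis–Hillman reaction under amine catalysis, in which the new carbinol centre is formed without control (it becomes sp2 in step 9) and the dioxolane centre is kept.

Step 9
Reactants: 13 tert-butyl 2-{[(4R)-2,2-dimethyl-1,3-dioxolan-4-yl](hydroxy)methyl}prop-2-enoate
Product: 14 tert-butyl (2Z)-2-(bromomethyl)-3-[(4S)-2,2-dimethyl-1,3-dioxolan-4-yl]prop-2-enoate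
Conditions: NBS, Me2S, CH2Cl2, −20 °C → rt
Reagents that add atoms: N-bromosuccinimide, O=C1CCC(=O)N1Br
Why: Activation of the allylic alcohol as an alkoxysulfonium salt and SN2′ attack of bromide with allylic transposition should give the thermodynamically preferred (Z)-2-(bromomethyl)alkenoate from both carbinol epimers under conditions that spare the acetonide and the tert-butyl ester.

Step 10
Reactants: 10 1-[(5S)-5-methyl-4-oxo-5-(2-oxoethyl)-4,5-dihydrofuran-2-yl]ethenyl trifluoromethanesulfonate; 14 tert-butyl (2Z)-2-(bromomethyl)-3-[(4S)-2,2-dimethyl-1,3-dioxolan-4-yl]prop-2-enoate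
Product: 15 tert-butyl (3R,4R)-3-[(4S)-2,2-dimethyl-1,3-dioxolan-4-yl]-4-hydroxy-2-methylidene-5-[(2S)-2-methyl-3-oxo-5-(1-{[(trifluoromethyl)sulfonyl]oxy}ethenyl)-2,3-dihydrofuran-2-yl]pentanoate
Conditions: indium powder (1.5 equiv), THF/H2O (1:1), rt
Reagents that add atoms: none
Why: Indium Barbier allylation through a closed six-membered chair transition state, in which the (Z)-allylindium places C6 axial and the aldehyde substituent equatorial (the C7/C8 relationship that Z-configured 2-(bromomethyl)alkenoates give), while allylic 1,3-strain holds the C6–H bond in the alkene plane so that the aldehyde should enter anti to the dioxolane oxygen and fix the absolute sense (7R,8R), and the tert-butyl ester keeps the new alkoxide from lactonising.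

Step 11
Reactants: 15 the homoallylic alcohol from step 10
Product: 16 tert-butyl (3R,4R)-3-[(4S)-2,2-dimethyl-1,3-dioxolan-4-yl]-2-methylidene-4-[(2-methylpropanoyl)oxy]-5-[(2S)-2-methyl-3-oxo-5-(1-{[(trifluoromethyl)sulfonyl]oxy}ethenyl)-2,3-dihydrofuran-2-yl]pentanoate
Conditions: isobutyric anhydride, Et3N, DMAP (cat.), CH2Cl2, 0 °C → rt
Reagents that add atoms: isobutyric anhydride, CC(C)C(=O)OC(=O)C(C)C
Why: DMAP-catalysed acylation of the only free hydroxyl installs the isobutyrate of the target before any other hydroxyl is set free.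

Step 12
Reactants: 16 the isobutyrate from step 11
Product: 17 tert-butyl (3S,4R)-3-[(1S)-1,2-dihydroxyethyl]-2-methylidene-4-[(2-methylpropanoyl)oxy]-5-[(2S)-2-methyl-3-oxo-5-(1-{[(trifluoromethyl)sulfonyl]oxy}ethenyl)-2,3-dihydrofuran-2-yl]pentanoate
Conditions: AcOH/H2O (4:1), 40 °C
Reagents that add atoms: none
Why: Mild acid hydrolysis removes the terminal acetonide while the tert-butyl ester, the isobutyrate and the enol triflate should survive aqueous acetic acid.

Step 13
Reactants: 17 the diol from step 12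
Product: 18 tert-butyl (3R,4R)-2-methylidene-4-[(2-methylpropanoyl)oxy]-3-[(2S)-oxiran-2-yl]-5-[(2S)-2-methyl-3-oxo-5-(1-{[(trifluoromethyl)sulfonyl]oxy}ethenyl)-2,3-dihydrofuran-2-yl]pentanoate
Conditions: PPh3, DIAD, toluene, 60 °C
Reagents that add atoms: none
Why: Mitsunobu cyclodehydration of the 1,2-diol, in which the less hindered primary hydroxyl is activated as the oxyphosphonium ion and displaced by the secondary oxygen, so the terminal epoxide should form with retention at C6.

Step 14
Reactants: 18 the epoxide from step 13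
Product: 19 (1R)-1-[(2R,3R)-2-(hydroxymethyl)-4-methylidene-5-oxooxolan-3-yl]-2-[(2S)-2-methyl-3-oxo-5-(1-{[(trifluoromethyl)sulfonyl]oxy}ethenyl)-2,3-dihydrofuran-2-yl]ethyl 2-methylpropanoate
Conditions: BF3·OEt2 (0.3 equiv), CH2Cl2, −40 → 0 °C; aq NaHCO3
Reagents that add atoms: none
Why: The Lewis acid activates the epoxide, the carbonyl oxygen of the tert-butyl ester attacks C6 in the favoured 5-exo mode with inversion and the dialkoxycarbenium ion loses isobutene (epoxide-opening lactonisation with ester participation), which should turn the 6-epi centre into the (6R) centre of the cis-fused lactone and free the C5 hydroxyl.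

Step 15
Reactants: 19 the hydroxymethyl lactone from step 14
Product: 20 (1R)-1-[(2R,3R)-2-formyl-4-methylidene-5-oxooxolan-3-yl]-2-[(2S)-2-methyl-3-oxo-5-(1-{[(trifluoromethyl)sulfonyl]oxy}ethenyl)-2,3-dihydrofuran-2-yl]ethyl 2-methylpropanoate
Conditions: Dess–Martin periodinane, NaHCO3, CH2Cl2, 0 °C → rt; crude aldehyde used directly
Reagents that add atoms: none
Why: Dess–Martin oxidation under buffered, non-basic conditions should give the α-acyloxy aldehyde without epimerisation at C6.

Step 16
Reactants: 20 the triflate aldehyde from step 15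
Product: 21 the target, (5S,6R,7R,8R,10S)-3,10-epoxy-5-hydroxy-1-oxogermacra-2,4(15),11(13)-trien-12,6-olid-8-yl 2-methylpropanoate
Conditions: CrCl2 (10 equiv), NiCl2 (0.2 equiv), degassed DMSO, rt, syringe-pump addition of 20 to a final 2 mM
Reagents that add atoms: none
Why: Zerovalent nickel (formed from NiCl2 by divalent chromium) inserts into the C4–OTf bond, the alkenyl group passes to chromium, and the trivalent alkenylchromium adds to the C5 aldehyde, an intramolecular Nozaki–Hiyama–Kishi reaction for which medium-ring closures of alkenyl triflates and iodides onto aldehydes are the closest precedent. The step closes the nine-membered oxacycle O–C3–C4–C5–C6–C7–C8–C9–C10, and with it the ten-membered carbocyclic perimeter, in the exo-trig mode at the aldehyde carbon, with the furanone and the lactone already in place. The new C5 stereocentre is controlled by C6: the alkenyl group should enter anti to the C6–O bond of the non-chelated α-acyloxy aldehyde (Felkin–Anh), which gives the 5,6-anti carbinol of the target, and the cis fusion of the lactone, which puts C5 and the C8 arm on one face, favours the same approach. The step needs chemoselectivity for the aldehyde over the ketone, the two esters and the lactone, which the low basicity of organochromium reagents secures. It also needs ring closure to outrun oligomerisation, which high dilution and the preorganisation by the cis-lactone and the planar furanone should secure. The product is the free C5 alcohol, so no protecting group remains to be removed.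

**Compound list**

1 | D-lactic acid, (R)-2-hydroxypropanoic acid | C[C@@H](O)C(=O)O | starting material
2 | (2R,5R)-2-tert-butyl-5-methyl-1,3-dioxolan-4-one (cis) | C[C@H]1O[C@@H](C(C)(C)C)OC1=O | intermediate
3 | (2R,5S)-2-tert-butyl-5-methyl-5-(prop-2-en-1-yl)-1,3-dioxolan-4-one | C[C@@]1(CC=C)O[C@@H](C(C)(C)C)OC1=O | intermediate
4 | (2S)-2-hydroxy-N-methoxy-N,2-dimethylpent-4-enamide | C=CC[C@](C)(O)C(=O)N(C)OC | intermediate
5 | 2-ethynyl-2-methyl-1,3-dioxolane | C#CC1(C)OCCO1 | starting material
6 | (4S)-4-hydroxy-4-methyl-1-(2-methyl-1,3-dioxolan-2-yl)hept-6-en-1-yn-3-one | C=CC[C@](C)(O)C(=O)C#CC1(C)OCCO1 | intermediate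
7 | (2S)-2-methyl-5-(2-methyl-1,3-dioxolan-2-yl)-2-(prop-2-en-1-yl)furan-3(2H)-one | C=CC[C@]1(C)OC(=CC1=O)C2(C)OCCO2 | intermediate (not isolated)
8 | (2S)-5-acetyl-2-methyl-2-(prop-2-en-1-yl)furan-3(2H)-one | C=CC[C@]1(C)OC(=CC1=O)C(C)=O | intermediate
9 | 1-[(5S)-5-methyl-4-oxo-5-(prop-2-en-1-yl)-4,5-dihydrofuran-2-yl]ethenyl trifluoromethanesulfonate | C=CC[C@]1(C)OC(=CC1=O)C(=C)OS(=O)(=O)C(F)(F)F | intermediate
10 | 1-[(5S)-5-methyl-4-oxo-5-(2-oxoethyl)-4,5-dihydrofuran-2-yl]ethenyl trifluoromethanesulfonate | O=CC[C@]1(C)OC(=CC1=O)C(=C)OS(=O)(=O)C(F)(F)F | intermediate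
11 | (R)-2,2-dimethyl-1,3-dioxolane-4-carbaldehyde (D-glyceraldehyde acetonide) | O=C[C@H]1COC(C)(C)O1 | starting material
12 | tert-butyl acrylate | C=CC(=O)OC(C)(C)C | starting material
13 | tert-butyl 2-{[(4R)-2,2-dimethyl-1,3-dioxolan-4-yl](hydroxy)methyl}prop-2-enoate (both carbinol epimers) | C=C(C(=O)OC(C)(C)C)C(O)[C@H]1COC(C)(C)O1 | intermediate
14 | tert-butyl (2Z)-2-(bromomethyl)-3-[(4S)-2,2-dimethyl-1,3-dioxolan-4-yl]prop-2-enoate | BrC/C(C(=O)OC(C)(C)C)=C\[C@H]1COC(C)(C)O1 | intermediate
15 | tert-butyl (3R,4R)-3-[(4S)-2,2-dimethyl-1,3-dioxolan-4-yl]-4-hydroxy-2-methylidene-5-[(2S)-2-methyl-3-oxo-5-(1-{[(trifluoromethyl)sulfonyl]oxy}ethenyl)-2,3-dihydrofuran-2-yl]pentanoate | C=C(C(=O)OC(C)(C)C)[C@@H]([C@H]2COC(C)(C)O2)[C@H](O)C[C@]1(C)OC(=CC1=O)C(=C)OS(=O)(=O)C(F)(F)F | intermediate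
16 | tert-butyl (3R,4R)-3-[(4S)-2,2-dimethyl-1,3-dioxolan-4-yl]-2-methylidene-4-[(2-methylpropanoyl)oxy]-5-[(2S)-2-methyl-3-oxo-5-(1-{[(trifluoromethyl)sulfonyl]oxy}ethenyl)-2,3-dihydrofuran-2-yl]pentanoate | C=C(C(=O)OC(C)(C)C)[C@@H]([C@H]2COC(C)(C)O2)[C@H](OC(=O)C(C)C)C[C@]1(C)OC(=CC1=O)C(=C)OS(=O)(=O)C(F)(F)F | intermediate
17 | tert-butyl (3S,4R)-3-[(1S)-1,2-dihydroxyethyl]-2-methylidene-4-[(2-methylpropanoyl)oxy]-5-[(2S)-2-methyl-3-oxo-5-(1-{[(trifluoromethyl)sulfonyl]oxy}ethenyl)-2,3-dihydrofuran-2-yl]pentanoate | C=C(C(=O)OC(C)(C)C)[C@@H]([C@H](O)CO)[C@H](OC(=O)C(C)C)C[C@]1(C)OC(=CC1=O)C(=C)OS(=O)(=O)C(F)(F)F | intermediate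
18 | tert-butyl (3R,4R)-2-methylidene-4-[(2-methylpropanoyl)oxy]-3-[(2S)-oxiran-2-yl]-5-[(2S)-2-methyl-3-oxo-5-(1-{[(trifluoromethyl)sulfonyl]oxy}ethenyl)-2,3-dihydrofuran-2-yl]pentanoate | C=C(C(=O)OC(C)(C)C)[C@@H]([C@H]2CO2)[C@H](OC(=O)C(C)C)C[C@]1(C)OC(=CC1=O)C(=C)OS(=O)(=O)C(F)(F)F | intermediate
19 | (1R)-1-[(2R,3R)-2-(hydroxymethyl)-4-methylidene-5-oxooxolan-3-yl]-2-[(2S)-2-methyl-3-oxo-5-(1-{[(trifluoromethyl)sulfonyl]oxy}ethenyl)-2,3-dihydrofuran-2-yl]ethyl 2-methylpropanoate | C=C1C(=O)O[C@@H](CO)[C@H]1[C@H](OC(=O)C(C)C)C[C@]1(C)OC(=CC1=O)C(=C)OS(=O)(=O)C(F)(F)F | intermediate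
20 | (1R)-1-[(2R,3R)-2-formyl-4-methylidene-5-oxooxolan-3-yl]-2-[(2S)-2-methyl-3-oxo-5-(1-{[(trifluoromethyl)sulfonyl]oxy}ethenyl)-2,3-dihydrofuran-2-yl]ethyl 2-methylpropanoate | C=C1C(=O)O[C@@H](C=O)[C@H]1[C@H](OC(=O)C(C)C)C[C@]1(C)OC(=CC1=O)C(=C)OS(=O)(=O)C(F)(F)F | intermediate
21 | CNP0384113.2, (5S,6R,7R,8R,10S)-3,10-epoxy-5-hydroxy-1-oxogermacra-2,4(15),11(13)-trien-12,6-olid-8-yl 2-methylpropanoate | C=C1C(=O)O[C@@H]2[C@H]1[C@H](OC(=O)C(C)C)C[C@]1(C)OC(=CC1=O)C(=C)[C@@H]2O | target

**Totals**
Total step count: 16. Longest linear sequence: 14 (steps 1–7 and 10–16).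

**Steps most likely to fail**

Step 16 (ring closure). What may go wrong: addition of the alkenylchromium to the aldehyde of a second molecule in place of closure of the strained ring, and, where the ring does close, attack on the other aldehyde face under the conformational control of the forming ring. Fallback, setting out from 20 and returning at 21: the ring is closed as before, and C5 is then set by a ketone reduction instead of by the C–C bond formation. The 5-epimeric alcohol F1 (or the epimer mixture) is oxidised with Dess–Martin periodinane to the cross-conjugated C5 ketone F2. A Corey–Bakshi–Shibata reduction ((S)-2-methyl-CBS-oxazaborolidine, catecholborane, toluene, −78 °C), with the alkenyl side as the large group, should then return the (5S) alcohol 21.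

Step 10 (fragment union). What may go wrong: entry of the aldehyde on the other face of the allylindium (syn to the dioxolane oxygen), or poor facial discrimination, which would set C7 and C8 wrongly with respect to C6. Fallback, setting out from 10 and returning at 19: the opposite sense of induction is put to use and the lactone is closed with retention instead of inversion. Purchased (S)-glyceraldehyde acetonide F3 is taken through the reactions of steps 8 and 9 to the adduct F4 and the enantiomeric bromide F5. Indium coupling with 10 should then give the alcohol F6, with C7 and C8 as before and C6 already in the configuration of the target. Acylation as in step 11 gives the isobutyrate F7. Aqueous trifluoroacetic acid then removes the acetonide and the tert-butyl ester and closes the lactone by acylation of the C6 hydroxyl, giving 19; steps 12 to 14 are then not needed.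

Step 14 (lactonisation with inversion). What may go wrong: participation of the isobutyrate carbonyl at C6 through a six-membered acyloxonium ion (acyl migration), or opening at C5, in competition with the 5-exo attack of the tert-butyl ester; partial activation of the secondary hydroxyl in step 13 would also erode the configuration at C6. Fallback, setting out from 17 and returning at 19: the inversion is done by carboxylate displacement of a sulfonate instead of epoxide opening. The primary hydroxyl is silylated (TBSCl, imidazole) to the silyl ether F8, and the secondary hydroxyl is converted into the mesylate F9 (MsCl, Et3N). The tert-butyl ester is cleaved to the acid F10 (TMSOTf, 2,6-lutidine; aqueous work-up). The caesium carboxylate then displaces the mesylate in an intramolecular SN2 reaction with inversion (Cs2CO3, DMF) to give the silylated lactone F11, and HF·pyridine removes the silyl group to give 19.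

Further compounds
F1 | step 16 | 5-epimer of 21, (5R,6R,7R,8R,10S) | C=C1C(=O)O[C@@H]2[C@H]1[C@H](OC(=O)C(C)C)C[C@]1(C)OC(=CC1=O)C(=C)[C@H]2O
F2 | step 16 | (6R,7R,8R,10S)-3,10-epoxy-1,5-dioxogermacra-2,4(15),11(13)-trien-12,6-olid-8-yl 2-methylpropanoate | C=C1C(=O)O[C@@H]2[C@H]1[C@H](OC(=O)C(C)C)C[C@]1(C)OC(=CC1=O)C(=C)C2=O
F3 | step 10 | (S)-2,2-dimethyl-1,3-dioxolane-4-carbaldehyde (L-glyceraldehyde acetonide, purchased) | O=C[C@@H]1COC(C)(C)O1
F4 | step 10 | tert-butyl 2-{[(4S)-2,2-dimethyl-1,3-dioxolan-4-yl](hydroxy)methyl}prop-2-enoate (both carbinol epimers) | C=C(C(=O)OC(C)(C)C)C(O)[C@@H]1COC(C)(C)O1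
F5 | step 10 | tert-butyl (2Z)-2-(bromomethyl)-3-[(4R)-2,2-dimethyl-1,3-dioxolan-4-yl]prop-2-enoate | BrC/C(C(=O)OC(C)(C)C)=C\[C@@H]1COC(C)(C)O1
F6 | step 10 | tert-butyl (3R,4R)-3-[(4R)-2,2-dimethyl-1,3-dioxolan-4-yl]-4-hydroxy-2-methylidene-5-[(2S)-2-methyl-3-oxo-5-(1-{[(trifluoromethyl)sulfonyl]oxy}ethenyl)-2,3-dihydrofuran-2-yl]pentanoate | C=C(C(=O)OC(C)(C)C)[C@@H]([C@@H]2COC(C)(C)O2)[C@H](O)C[C@]1(C)OC(=CC1=O)C(=C)OS(=O)(=O)C(F)(F)F
F7 | step 10 | tert-butyl (3R,4R)-3-[(4R)-2,2-dimethyl-1,3-dioxolan-4-yl]-2-methylidene-4-[(2-methylpropanoyl)oxy]-5-[(2S)-2-methyl-3-oxo-5-(1-{[(trifluoromethyl)sulfonyl]oxy}ethenyl)-2,3-dihydrofuran-2-yl]pentanoate | C=C(C(=O)OC(C)(C)C)[C@@H]([C@@H]2COC(C)(C)O2)[C@H](OC(=O)C(C)C)C[C@]1(C)OC(=CC1=O)C(=C)OS(=O)(=O)C(F)(F)F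
F8 | step 14 | tert-butyl (3S,4R)-3-[(1S)-2-{[tert-butyl(dimethyl)silyl]oxy}-1-hydroxyethyl]-2-methylidene-4-[(2-methylpropanoyl)oxy]-5-[(2S)-2-methyl-3-oxo-5-(1-{[(trifluoromethyl)sulfonyl]oxy}ethenyl)-2,3-dihydrofuran-2-yl]pentanoate | C=C(C(=O)OC(C)(C)C)[C@@H]([C@H](O)CO[Si](C)(C)C(C)(C)C)[C@H](OC(=O)C(C)C)C[C@]1(C)OC(=CC1=O)C(=C)OS(=O)(=O)C(F)(F)F
F9 | step 14 | tert-butyl (3R,4R)-3-[(1S)-2-{[tert-butyl(dimethyl)silyl]oxy}-1-(methanesulfonyloxy)ethyl]-2-methylidene-4-[(2-methylpropanoyl)oxy]-5-[(2S)-2-methyl-3-oxo-5-(1-{[(trifluoromethyl)sulfonyl]oxy}ethenyl)-2,3-dihydrofuran-2-yl]pentanoate | C=C(C(=O)OC(C)(C)C)[C@@H]([C@H](OS(C)(=O)=O)CO[Si](C)(C)C(C)(C)C)[C@H](OC(=O)C(C)C)C[C@]1(C)OC(=CC1=O)C(=C)OS(=O)(=O)C(F)(F)F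
F10 | step 14 | (3R,4R)-3-[(1S)-2-{[tert-butyl(dimethyl)silyl]oxy}-1-(methanesulfonyloxy)ethyl]-2-methylidene-4-[(2-methylpropanoyl)oxy]-5-[(2S)-2-methyl-3-oxo-5-(1-{[(trifluoromethyl)sulfonyl]oxy}ethenyl)-2,3-dihydrofuran-2-yl]pentanoic acid | C=C(C(=O)O)[C@@H]([C@H](OS(C)(=O)=O)CO[Si](C)(C)C(C)(C)C)[C@H](OC(=O)C(C)C)C[C@]1(C)OC(=CC1=O)C(=C)OS(=O)(=O)C(F)(F)F
F11 | step 14 | (1R)-1-[(2R,3R)-2-({[tert-butyl(dimethyl)silyl]oxy}methyl)-4-methylidene-5-oxooxolan-3-yl]-2-[(2S)-2-methyl-3-oxo-5-(1-{[(trifluoromethyl)sulfonyl]oxy}ethenyl)-2,3-dihydrofuran-2-yl]ethyl 2-methylpropanoate | C=C1C(=O)O[C@@H](CO[Si](C)(C)C(C)(C)C)[C@H]1[C@H](OC(=O)C(C)C)C[C@]1(C)OC(=CC1=O)C(=C)OS(=O)(=O)C(F)(F)F
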